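**Retrosynthetic overview**
1. Target 19 comes from hydrogenolysis of both benzyl ethers of the 8,3'-di-O-benzyl flavone 18.
2. Ring C is the only ring built and is closed last. It comes from oxidative cyclisation (O1–C2 bond, then C2=C3) of the 2'-hydroxychalcone 15.
3. The key C–C bond (Cα=Cβ of 15) comes from a Claisen–Schmidt aldol condensation of ring A acetophenone 9 with ring B aldehyde 13.
4. Acetophenone 9 comes from symmetrical 1,2,3,4-tetramethoxybenzene 4 (made from 2,3,4-trimethoxybenzaldehyde 1) by acetylation, chelation-guided cleavage of the 2- and 3-OMe groups, and 3-O-benzylation.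
5. Aldehyde 13 comes from 5-bromovanillin 10 by Br→OH exchange, selective 4-O-methylation and benzylation. Rings A and B are bought.

Assumption: the target SMILES holds no stereocentre, so the flavone is achiral and there is no enantiomer to select. The only stereo-element on the route is the E alkene of chalcone 15. The racemic centres in 14, 16 and 17 are transient and are erased.

**Step 1**
Reactants: 1 2,3,4-trimethoxybenzaldehyde
Product: 3 2,3,4-trimethoxyphenol, via aryl formate 2 (not isolated)
Conditions: mCPBA (1.3 equiv), CH2Cl2, 0 °C → rt; aq NaHCO3 wash; then K2CO3 (0.2 equiv), MeOH, rt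
Reagents that add atoms: mCPBA, O=C(OO)c1cccc(Cl)c1
Why: In this Baeyer–Villiger oxidation the electron-rich aryl group migrates to give the formate, which base-catalysed methanolysis converts to the phenol.

**Step 2**
Reactants: 3 2,3,4-trimethoxyphenol
Product: 4 1,2,3,4-tetramethoxybenzene
Conditions: MeI (1.5 equiv), K2CO3 (2 equiv), acetone, reflux
Reagents that add atoms: methyl iodide, CI
Why: This Williamson O-methylation gives a symmetrical arene, so the next step has no regiochemical choice.

**Step 3**
Reactants: 4 1,2,3,4-tetramethoxybenzene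
Product: 5 1-(2,3,4,5-tetramethoxyphenyl)ethan-1-one
Conditions: AcCl (1.1 equiv), AlCl3 (1.2 equiv), CH2Cl2, −10 → 0 °C, 1 h; ice/1 M HCl
Reagents that add atoms: acetyl chloride, CC(=O)Cl
Why: In this Friedel–Crafts acylation the two free positions are equivalent by symmetry, and the new acyl group deactivates the ring against a second acylation.

**Step 4**
Reactants: 5 1-(2,3,4,5-tetramethoxyphenyl)ethan-1-one
Product: 8 1-(2,3-dihydroxy-4,5-dimethoxyphenyl)ethan-1-one, via aryloxydichloroborane chelate 6 (not isolated), via cyclic chloroborate 7 (not isolated)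
Conditions: BCl3 (2.2 equiv, 1 M in CH2Cl2), CH2Cl2, −10 °C → rt; then ice-water/1 M HCl
Reagents that add atoms: none
Why: In this chelation-directed Lewis acid ether cleavage, carbonyl-bound BCl3 cleaves the ortho 2-OMe, the boron held on O-2 then cleaves the neighbouring 3-OMe to close a five-membered borate, the unchelated 4- and 5-OMe groups resist BCl3 at or below rt, and water releases the catechol.

**Step 5**
Reactants: 8 1-(2,3-dihydroxy-4,5-dimethoxyphenyl)ethan-1-one
Product: 9 1-[3-(benzyloxy)-2-hydroxy-4,5-dimethoxyphenyl]ethan-1-one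
Conditions: BnBr (1.0 equiv), K2CO3 (1.1 equiv), acetone, reflux, N2
Reagents that add atoms: benzyl bromide, BrCc1ccccc1
Why: This Williamson etherification is selective because the 2-OH is locked in a strong hydrogen bond to the acetyl carbonyl (as is the 5-OH of flavones), so one equivalent of BnBr with a weak base alkylates only the 3-OH.

**Step 6**
Reactants: 10 5-bromovanillin (3-bromo-4-hydroxy-5-methoxybenzaldehyde)
Product: 11 3,4-dihydroxy-5-methoxybenzaldehyde
Conditions: NaOH (8% aq, 7 equiv), Cu powder (cat.), reflux, N2, 24 h; then HCl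
Reagents that add atoms: sodium hydroxide, [Na+].[OH-]
Why: This copper-catalysed Ullmann-type hydroxylation of the aryl bromide works because the phenoxide form protects the aldehyde from Cannizzaro disproportionation.

**Step 7**
Reactants: 11 3,4-dihydroxy-5-methoxybenzaldehyde
Product: 12 3-hydroxy-4,5-dimethoxybenzaldehyde
Conditions: Me2SO4 (1.05 equiv), Na2CO3 (1.1 equiv), acetone, reflux, N2
Reagents that add atoms: dimethyl sulfate, COS(=O)(=O)OC
Why: This Williamson methylation is selective because the 4-OH para to the formyl group is the more acidic, so a weak base forms and alkylates only that phenoxide.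

**Step 8**
Reactants: 12 3-hydroxy-4,5-dimethoxybenzaldehyde
Product: 13 3-(benzyloxy)-4,5-dimethoxybenzaldehyde
Conditions: BnBr (1.2 equiv), K2CO3 (1.5 equiv), DMF, 60 °C
Reagents that add atoms: benzyl bromide, BrCc1ccccc1
Why: This Williamson etherification of the only free phenol masks it against the strong base and the oxidant of the next two steps.

**Step 9**
Reactants: 9 1-[3-(benzyloxy)-2-hydroxy-4,5-dimethoxyphenyl]ethan-1-one; 13 3-(benzyloxy)-4,5-dimethoxybenzaldehyde
Product: 15 (E)-1-[3-(benzyloxy)-2-hydroxy-4,5-dimethoxyphenyl]-3-[3-(benzyloxy)-4,5-dimethoxyphenyl]prop-2-en-1-one, via aldol adduct 14 (not isolated)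
Conditions: KOH (50% aq, 10 equiv), EtOH, rt, 36–48 h; then cold 1 M HCl to pH 3
Reagents that add atoms: none
Why: In this Claisen–Schmidt crossed aldol condensation the methyl ketone enolate adds to the non-enolisable aldehyde, and E1cB loss of water gives the conjugated, thermodynamically preferred E enone.

**Step 10**
Reactants: 15 the (E)-2'-hydroxychalcone
Product: 18 8-(benzyloxy)-2-[3-(benzyloxy)-4,5-dimethoxyphenyl]-6,7-dimethoxy-4H-chromen-4-one, via flavanone 16 (not isolated), via 3-iodoflavanone 17 (not isolated)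
Conditions: I2 (10 mol%), DMSO, 130 °C, 2–3 h; aq Na2S2O3 wash
Reagents that add atoms: none
Why: In this I2/DMSO oxidative cyclisation, oxa-Michael closure is followed by α-iodination and loss of HI to give the flavone, DMSO re-oxidises HI to I2, and aryl benzyl and methyl ethers tolerate the conditions.

**Step 11**
Reactants: 18 8-(benzyloxy)-2-[3-(benzyloxy)-4,5-dimethoxyphenyl]-6,7-dimethoxy-4H-chromen-4-one
Product: 19 8-hydroxy-2-(3-hydroxy-4,5-dimethoxyphenyl)-6,7-dimethoxy-4H-chromen-4-one (target)
Conditions: H2 (1 atm), 10% Pd/C, EtOAc–MeOH 1:1, rt, stopped when 18 and the mono-benzyl ethers are gone (TLC)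
Reagents that add atoms: none
Why: Catalytic hydrogenolysis of the two aryl benzyl ethers at 1 atm is much faster than reduction of the vinylogous-ester C2=C3 bond of the flavone, and no stereocentre is formed.

**Compound list**
1 | 2,3,4-trimethoxybenzaldehyde | COc1ccc(C=O)c(OC)c1OC | starting material
2 | 2,3,4-trimethoxyphenyl formate | COc1ccc(OC=O)c(OC)c1OC | intermediate (not isolated)
3 | 2,3,4-trimethoxyphenol | COc1ccc(O)c(OC)c1OC | intermediate
4 | 1,2,3,4-tetramethoxybenzene | COc1ccc(OC)c(OC)c1OC | intermediate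
5 | 1-(2,3,4,5-tetramethoxyphenyl)ethan-1-one | CC(=O)c1cc(OC)c(OC)c(OC)c1OC | intermediate
6 | (6-acetyl-2,3,4-trimethoxyphenoxy)dichloroborane, carbonyl-chelated | CC(=O)c1cc(OC)c(OC)c(OC)c1OB(Cl)Cl | intermediate (not isolated)
7 | 1-(2-chloro-6,7-dimethoxy-1,3,2-benzodioxaborol-4-yl)ethan-1-one | CC(=O)c1cc(OC)c(OC)c2OB(Cl)Oc12 | intermediate (not isolated)
8 | 1-(2,3-dihydroxy-4,5-dimethoxyphenyl)ethan-1-one | CC(=O)c1cc(OC)c(OC)c(O)c1O | intermediate
9 | 1-[3-(benzyloxy)-2-hydroxy-4,5-dimethoxyphenyl]ethan-1-one | CC(=O)c1cc(OC)c(OC)c(OCc2ccccc2)c1O | intermediate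
10 | 5-bromovanillin (3-bromo-4-hydroxy-5-methoxybenzaldehyde) | COc1cc(C=O)cc(Br)c1O | starting material
11 | 3,4-dihydroxy-5-methoxybenzaldehyde | COc1cc(C=O)cc(O)c1O | intermediate
12 | 3-hydroxy-4,5-dimethoxybenzaldehyde | COc1cc(C=O)cc(O)c1OC | intermediate
13 | 3-(benzyloxy)-4,5-dimethoxybenzaldehyde | COc1cc(C=O)cc(OCc2ccccc2)c1OC | intermediate
14 | 1-[3-(benzyloxy)-2-hydroxy-4,5-dimethoxyphenyl]-3-[3-(benzyloxy)-4,5-dimethoxyphenyl]-3-hydroxypropan-1-one (racemic) | COc1cc(C(O)CC(=O)c2cc(OC)c(OC)c(OCc3ccccc3)c2O)cc(OCc2ccccc2)c1OC | intermediate (not isolated)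
15 | (E)-1-[3-(benzyloxy)-2-hydroxy-4,5-dimethoxyphenyl]-3-[3-(benzyloxy)-4,5-dimethoxyphenyl]prop-2-en-1-one | COc1cc(/C=C/C(=O)c2cc(OC)c(OC)c(OCc3ccccc3)c2O)cc(OCc2ccccc2)c1OC | intermediate
16 | 8-(benzyloxy)-2-[3-(benzyloxy)-4,5-dimethoxyphenyl]-6,7-dimethoxychroman-4-one (racemic) | COc1cc(C2CC(=O)c3cc(OC)c(OC)c(OCc4ccccc4)c3O2)cc(OCc2ccccc2)c1OC | intermediate (not isolated)
17 | 8-(benzyloxy)-2-[3-(benzyloxy)-4,5-dimethoxyphenyl]-3-iodo-6,7-dimethoxychroman-4-one (racemic, relative configuration not defined) | COc1cc(C2Oc3c(OCc4ccccc4)c(OC)c(OC)cc3C(=O)C2I)cc(OCc2ccccc2)c1OC | intermediate (not isolated)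
18 | 8-(benzyloxy)-2-[3-(benzyloxy)-4,5-dimethoxyphenyl]-6,7-dimethoxy-4H-chromen-4-one | COc1cc(-c2cc(=O)c3cc(OC)c(OC)c(OCc4ccccc4)c3o2)cc(OCc2ccccc2)c1OC | intermediate
19 | 8-hydroxy-2-(3-hydroxy-4,5-dimethoxyphenyl)-6,7-dimethoxy-4H-chromen-4-one (achiral) | COc1cc(-c2cc(=O)c3cc(OC)c(OC)c(O)c3o2)cc(O)c1OC | target

**Total step count:** 11
**Longest linear sequence:** 8 steps (steps 1, 2, 3, 4, 5, 9, 10, 11). The ring B branch (steps 6–8) joins at step 9.

**Three steps most likely to fail**

Step 4 may stop at the mono-phenol or go on to cleave the 4-OMe. The fallback makes the catechol by oxidation instead of by double ether cleavage at the ketone stage. It sets out from 1. AlCl3 (1.1 equiv, CH2Cl2, rt) removes only the methyl group ortho to the formyl group and gives 2-hydroxy-3,4-dimethoxybenzaldehyde F1. Dakin oxidation (H2O2, aq NaOH, N2, rt) exchanges the formyl group for a hydroxyl and gives 3,4-dimethoxybenzene-1,2-diol F2. Heating F2 in AcOH/BF3·OEt2 at 85 °C acetylates ortho to the terminal hydroxyl and para to the 3-OMe, because the ortho-hydroxy ketone is the thermodynamic product. The route is rejoined at 8.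

Step 5 may give mixtures of 2-O-, 3-O- and bis-benzyl ethers. The fallback replaces selective protection by exhaustive protection followed by chelation-controlled deprotection. It sets out from 8. BnBr (2.5 equiv), K2CO3, DMF at 70 °C gives 1-[2,3-bis(benzyloxy)-4,5-dimethoxyphenyl]ethan-1-one F3. MgBr2·OEt2 in toluene–Et2O at reflux binds between the carbonyl and O-2 and cleaves only the benzyl ether ortho to the acetyl group. The route is rejoined at 9.

Step 7 may methylate the wrong oxygen or both oxygens of the catechol. The fallback methylates first and brings in the 3-oxygen afterwards through boron, so no catechol has to be differentiated. It sets out from 10 and bypasses 11. MeI, K2CO3, DMF gives 3-bromo-4,5-dimethoxybenzaldehyde F4. Miyaura borylation (B2pin2, Pd(dppf)Cl2, KOAc, dioxane, 90 °C) gives 3,4-dimethoxy-5-(4,4,5,5-tetramethyl-1,3,2-dioxaborolan-2-yl)benzaldehyde F5. Mild oxidation with NaBO3·4H2O in THF–H2O at rt converts the C–B bond into C–OH without touching the aldehyde. The route is rejoined at 12.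

**Further compounds**
F1 | step 4 | 2-hydroxy-3,4-dimethoxybenzaldehyde | COc1ccc(C=O)c(O)c1OC
F2 | step 4 | 3,4-dimethoxybenzene-1,2-diol | COc1ccc(O)c(O)c1OC
F3 | step 5 | 1-[2,3-bis(benzyloxy)-4,5-dimethoxyphenyl]ethan-1-one | CC(=O)c1cc(OC)c(OC)c(OCc2ccccc2)c1OCc1ccccc1
F4 | step 7 | 3-bromo-4,5-dimethoxybenzaldehyde | COc1cc(C=O)cc(Br)c1OC
F5 | step 7 | 3,4-dimethoxy-5-(4,4,5,5-tetramethyl-1,3,2-dioxaborolan-2-yl)benzaldehyde | COc1cc(C=O)cc(B2OC(C)(C)C(C)(C)O2)c1OC
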